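**Assumption:** the target has no stereocentres (it is achiral), so "single enantiomer" is taken to mean the single geometric isomer drawn, with the geranyl C2'=C3' alkene E and the stilbene alkene E.

## Retrosynthetic overview
1. Disconnect the stilbene C(aryl)–C(vinyl) bond by a Heck reaction: 2-geranyl-4-iodophenol + 3,5-dihydroxystyrene. The Heck step sets the stilbene E geometry.
2. 2-Geranyl-4-iodophenol comes from ortho-C-geranylation of 4-iodophenol with geranyl bromide; the geranyl E geometry is bought in, and iodine blocks the para position.
3. 3,5-Dihydroxystyrene comes from Wittig methylenation of 3,5-dihydroxybenzaldehyde.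
4. No rings are formed; both benzene rings are purchased. The route uses no protecting groups and no acid, which avoids cyclisation of the ortho-geranyl phenol to a chroman.

## Route

**Step 1**
Reactants: **1** 4-iodophenol; **2** geranyl bromide [(2E)-1-bromo-3,7-dimethylocta-2,6-diene]
Product: **3** 2-[(2E)-3,7-dimethylocta-2,6-dien-1-yl]-4-iodophenol (2-geranyl-4-iodophenol)
Conditions: **1** (1.5 equiv), NaH (1.5 equiv), toluene, 0 °C → rt; then **2** (1.0 equiv), rt, 16 h; aq NH4Cl work-up (no strong acid)
Reagents that add atoms: geranyl bromide (compound **2**), CC(C)=CCC/C(C)=C/CBr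
Why: Ortho-selective C-allylation of a sodium phenoxide in a non-polar solvent, where the tight Na–O ion pair shields oxygen and delivers the allyl bromide to the ortho carbon. Para is blocked by iodine, and SN2 attack at the primary allylic carbon retains the 2E alkene. Excess phenoxide limits dialkylation, and the O-geranyl ether by-product is separable.

**Step 2**
Reactants: **4** 3,5-dihydroxybenzaldehyde; **5** methyltriphenylphosphonium bromide
Product: **6** 3,5-dihydroxystyrene (5-vinylbenzene-1,3-diol)
Conditions: **5** (3.3 equiv), KOtBu (3.2 equiv), THF, 0 °C → rt; aq NH4Cl work-up; add trace BHT and use promptly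
Reagents that add atoms: methyltriphenylphosphonium bromide (compound **5**, supplies CH2), C[P+](c1ccccc1)(c1ccccc1)c1ccccc1.[Br-]
Why: Wittig methylenation. Two equivalents of ylide are consumed deprotonating the phenols; the meta-phenoxides are not conjugated to the aldehyde, so it stays electrophilic toward the third equivalent.

**Step 3**
Reactants: **3** 2-geranyl-4-iodophenol; **6** 3,5-dihydroxystyrene (1.3 equiv)
Product: **7** schweinfurthin I, 5-[(E)-2-{3-[(2E)-3,7-dimethylocta-2,6-dien-1-yl]-4-hydroxyphenyl}ethenyl]benzene-1,3-diol
Conditions: Pd(OAc)2 (5 mol %), P(o-tol)3 (12 mol %), Et3N (3 equiv), DMF, 90 °C, Ar, trace BHT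
Reagents that add atoms: none
Why: Mizoroki–Heck coupling. The aryl–Pd–I species adds to the terminal styrene carbon far faster than to the trisubstituted geranyl alkenes, and syn β-hydride elimination gives the E-stilbene. Free phenols and the geranyl chain tolerate the mildly basic, acid-free conditions.

## Compound list
1 | 4-iodophenol | Oc1ccc(I)cc1 | starting material
2 | geranyl bromide, (2E)-1-bromo-3,7-dimethylocta-2,6-diene | CC(C)=CCC/C(C)=C/CBr | starting material
3 | 2-[(2E)-3,7-dimethylocta-2,6-dien-1-yl]-4-iodophenol | CC(C)=CCC/C(C)=C/Cc1cc(I)ccc1O | intermediate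
4 | 3,5-dihydroxybenzaldehyde | O=Cc1cc(O)cc(O)c1 | starting material
5 | methyltriphenylphosphonium bromide | C[P+](c1ccccc1)(c1ccccc1)c1ccccc1.[Br-] | starting material (reagent)
6 | 3,5-dihydroxystyrene (5-vinylbenzene-1,3-diol) | C=Cc1cc(O)cc(O)c1 | intermediate
7 | schweinfurthin I | CC(C)=CCC/C(C)=C/Cc1cc(/C=C/c2cc(O)cc(O)c2)ccc1O | target

## Summary
Total step count: 3
Longest linear sequence: 2 steps (1 → 3 → 7, or 4 → 6 → 7)

Steps most likely to fail, with fallbacks:
1. **Step 1 (ortho-C-geranylation).** Risks are O-alkylation, dialkylation, SN2' (linalyl-type) product and modest yield. Fallback: directed ortho-metalation instead of phenoxide alkylation. Protect 4-hydroxybenzaldehyde as its MOM ether and acetal, lithiate ortho to OMOM (n-BuLi/TMEDA), transmetalate to copper, and allylate with geranyl bromide. The resulting 3-geranyl-4-(MOM-oxy)benzaldehyde is then carried into the olefination fallback below.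
2. **Step 3 (Heck on unprotected partners).** Risks are Pd(II)-mediated cyclisation of the ortho-geranyl phenol, styrene polymerisation and 1,1-diaryl regioisomer. Fallback: form the stilbene by Horner–Wadsworth–Emmons olefination instead. React 3-geranyl-4-(MOM-oxy)benzaldehyde with diethyl 3,5-bis(MOM-oxy)benzylphosphonate (NaH, THF), which is E-selective, then remove the MOM groups with CSA/MeOH.
3. **Step 2 (Wittig on the free dihydroxybenzaldehyde).** Risks are an insoluble dianion and a polymerisation-prone product. Fallback: make the styrene by Suzuki–Miyaura vinylation of commercial 5-bromoresorcinol with potassium vinyltrifluoroborate. Alternatively, bis-TBS-protect **4** before the Wittig, run the Heck on the silyl ether, and finish with TBAF.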